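**Plan**

Labdane numbering is used for the decalin compounds: ring A = C1–C5 and C10, ring B = C5–C10, C17 = exocyclic CH2 on C8, C20 = methyl on C10, chain = C11–C16.

- Retrosynthesis: remove the C2 silyl ether, cut C12–C13 and C14–C15 (alkyl Grignard reagent + propargyl alcohol + CO2), cut C8=C17 (Wittig), then open ring A at C3–C4 together with the C2–O bond. Reconnecting C4 to C7 gives a pinane ketone, which is cut at C9–C11 (enolate alkylation) and C10–C1 (conjugate allylation) to reach verbenone.
- Enabling feature: ring B (C5–C10) with its C8 oxygen, the C20 methyl and the gem-dimethyl carbon C4 on C5 is the verbenone skeleton once the C4–C7 cyclobutane bond is broken. Scission of that bond next to the C8 carbonyl leaves a tertiary cation on C4 that C3 of an allyl group on C10 can reach through a six-membered chair.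
- Forward order: ring B comes with verbenone; C1–C3 and C11–C12 are attached on the bicycle; ring A closes in step 3; C17 and then C13–C16 follow.
- Stereochemistry: C5 from (1S,5S)-verbenone; C10 (and so the trans ring fusion) from conjugate addition anti to the gem-dimethyl bridge; C2 from anti addition across the alkene in a chair; C9 by base equilibration; the 13Z alkene from chelate-controlled anti-carbomagnesiation.

Key step: step 3

Remark: the alkylation of step 2 is assumed to occur anti to the gem-dimethyl bridge, which is of no consequence because this centre (C9) is equilibrated in step 4; in acetic anhydride the ring-opening step is expected to release the C8 oxygen as an enol acetate, not as the free ketone.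

**Route**

Step 1
Reactants: 1 (1S,5S)-(−)-verbenone; 2 allylmagnesium bromide
Product: 4 (1S,4S,5S)-4,6,6-trimethyl-4-(prop-2-en-1-yl)bicyclo[3.1.1]heptan-2-one, via trimethylsilyl enol ether 3 (not isolated)
Conditions: CuBr·SMe2 (1 equiv), TMSCl, THF, −78 °C; 1 M HCl, 0 °C
Reagents that add atoms: allylmagnesium bromide 2, C=CC[Mg]Br (chlorotrimethylsilane, C[Si](C)(C)Cl, appears only in 3)
Why: TMSCl-accelerated conjugate addition of the allylcopper reagent formed from 2 and CuBr·SMe2 should deliver the allyl group to the β-carbon from the face opposite the gem-dimethyl bridge, which sets the quaternary centre (later C10) with its methyl syn to the bridge, and the enol silane 3 is hydrolysed on acidic work-up.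

Step 2
Reactants: 4 (1S,4S,5S)-4,6,6-trimethyl-4-(prop-2-en-1-yl)bicyclo[3.1.1]heptan-2-one; 5 methyl bromoacetate
Product: 7 methyl 2-[(1S,3R,4R,5R)-4,6,6-trimethyl-2-oxo-4-(prop-2-en-1-yl)bicyclo[3.1.1]heptan-3-yl]acetate, via lithium enolate 6 (not isolated)
Conditions: LiN(iPr)2, THF, −78 °C; 5, DMPU, −78 → 0 °C
Reagents that add atoms: methyl bromoacetate 5, COC(=O)CBr (the lithium of LiN(iPr)2 appears only in 6)
Why: Because the other α-carbon is a bridgehead, LiN(iPr)2 can only form enolate 6, whose SN2 alkylation by the reactive α-bromo ester is expected on the face anti to the gem-dimethyl bridge, giving the arm cis to the allyl group at a centre (later C9) that is corrected in step 4.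

Step 3
Reactants: 7 methyl 2-[(1S,3R,4R,5R)-4,6,6-trimethyl-2-oxo-4-(prop-2-en-1-yl)bicyclo[3.1.1]heptan-3-yl]acetate
Product: 9 methyl 2-[(1R,4aR,7R,8aR)-2,7-diacetoxy-5,5,8a-trimethyl-1,4,4a,5,6,7,8,8a-octahydronaphthalen-1-yl]acetate, via ring-opened C4 cation 8 (not isolated)
Conditions: BF3·OEt2 (0.5 equiv), Zn(OAc)2 (0.2 equiv), Ac2O–AcOH (1:1), 0 °C → rt
Reagents that add atoms: acetic anhydride, CC(=O)OC(C)=O; acetic acid, CC(=O)O (co-solvent, equivalent source of the C2 acetate)
Why: Proposed new method: O-acetylation and BF3 activation of the C8 carbonyl let the strained C4–C7 cyclobutane bond ionise, giving the C7=C8 enol acetate and the tertiary C4 cation 8, which stays bonded to C5; the allyl terminus C3 then attacks C4 and acetate quenches the resulting secondary C2 cation. The closest known reactions are the BF3·OEt2/Zn(OAc)2/Ac2O opening of nopinone-type pinane ketones to monocyclic enol acetates carrying a tertiary acetate, and cation–olefin cyclisations onto a terminal vinyl group with carboxylate capture; their union in one flask is untested. Ring A closes in a 6-endo-trig mode through a chair in which the C5–C4 and C10–C1 bonds are both equatorial on ring B, so the trans ring fusion fixed in step 1 is carried over. The only new stereocentre, C2, is set by anti addition across the alkene: acetate enters anti to the forming C3–C4 bond, which is the equatorial position, trans to the C10 methyl. The step needs C–C bond formation at the weakly nucleophilic monosubstituted alkene to win over proton loss, acetate capture and hydride shift at the cation; acetate capture and proton loss are reversible in this medium, the gauche placement of C4 and the allyl CH2 on adjacent ring carbons keeps the alkene within reach, and attack through C3 and not C2 follows from the secondary versus primary cation. With acetic anhydride present the C8 oxygen emerges as its enol acetate and C9 keeps the configuration of 7, and both are settled in step 4.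

Step 4
Reactants: 9 methyl 2-[(1R,4aR,7R,8aR)-2,7-diacetoxy-5,5,8a-trimethyl-1,4,4a,5,6,7,8,8a-octahydronaphthalen-1-yl]acetate
Product: 10 methyl 2-[(1S,4aR,7R,8aR)-7-hydroxy-5,5,8a-trimethyl-2-oxodecahydronaphthalen-1-yl]acetate
Conditions: NaOMe (0.3 equiv), MeOH, rt
Reagents that add atoms: none
Why: Methoxide-catalysed transesterification should cleave the enol acetate and the secondary acetate while leaving the methyl ester as it is, and the C8 ketone enolises reversibly under these conditions so that C9 settles, under thermodynamic control, with the acetic ester arm equatorial and cis to the C10 methyl.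

Step 5
Reactants: 10 methyl 2-[(1S,4aR,7R,8aR)-7-hydroxy-5,5,8a-trimethyl-2-oxodecahydronaphthalen-1-yl]acetate
Product: 11 methyl 2-[(1S,4aR,7R,8aR)-7-{[tert-butyl(dimethyl)silyl]oxy}-5,5,8a-trimethyl-2-oxodecahydronaphthalen-1-yl]acetate
Conditions: TBSCl, imidazole, DMF, rt
Reagents that add atoms: tert-butyldimethylsilyl chloride, CC(C)(C)[Si](C)(C)Cl
Why: Imidazole-promoted silylation of the unhindered equatorial secondary alcohol is routine and installs a group that withstands ylide, hydride, phosphine/bromide and organomagnesium conditions.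

Step 6
Reactants: 11 methyl 2-[(1S,4aR,7R,8aR)-7-{[tert-butyl(dimethyl)silyl]oxy}-5,5,8a-trimethyl-2-oxodecahydronaphthalen-1-yl]acetate
Product: 12 methyl 2-[(1R,4aR,7R,8aR)-7-{[tert-butyl(dimethyl)silyl]oxy}-5,5,8a-trimethyl-2-methylidenedecahydronaphthalen-1-yl]acetate
Conditions: Ph3PCH3Br, KOtBu, THF, 0 → 60 °C
Reagents that add atoms: methyltriphenylphosphonium bromide, C[P+](c1ccccc1)(c1ccccc1)c1ccccc1.[Br-]
Why: Wittig methylenation with the non-stabilised ylide takes place at the ketone far faster than at the methyl ester, and C9 is already in its stable configuration, so enolisation by the basic ylide cannot erode it.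

Step 7
Reactants: 12 methyl 2-[(1R,4aR,7R,8aR)-7-{[tert-butyl(dimethyl)silyl]oxy}-5,5,8a-trimethyl-2-methylidenedecahydronaphthalen-1-yl]acetate
Product: 13 2-[(1R,4aR,7R,8aR)-7-{[tert-butyl(dimethyl)silyl]oxy}-5,5,8a-trimethyl-2-methylidenedecahydronaphthalen-1-yl]ethan-1-ol
Conditions: LiAlH4, THF, 0 °C; H2O, aq. NaOH
Reagents that add atoms: none
Why: Hydride reduction of the ester to the primary alcohol leaves the silyl ether and the 1,1-disubstituted alkene untouched.

Step 8
Reactants: 13 2-[(1R,4aR,7R,8aR)-7-{[tert-butyl(dimethyl)silyl]oxy}-5,5,8a-trimethyl-2-methylidenedecahydronaphthalen-1-yl]ethan-1-ol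
Product: 14 (1R,4aR,7R,8aR)-1-(2-bromoethyl)-7-{[tert-butyl(dimethyl)silyl]oxy}-5,5,8a-trimethyl-2-methylidenedecahydronaphthalene
Conditions: CBr4, PPh3, CH2Cl2, 0 °C
Reagents that add atoms: carbon tetrabromide, BrC(Br)(Br)Br
Why: Appel reaction in which bromide displaces the alkoxyphosphonium ion by SN2 at the unhindered primary carbon under neutral conditions that spare the silyl ether and the alkene.

Step 9
Reactants: 14 (1R,4aR,7R,8aR)-1-(2-bromoethyl)-7-{[tert-butyl(dimethyl)silyl]oxy}-5,5,8a-trimethyl-2-methylidenedecahydronaphthalene; 15 prop-2-yn-1-ol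
Product: 19 (2Z)-3-(acetoxymethyl)-5-[(1R,4aR,7R,8aR)-7-{[tert-butyl(dimethyl)silyl]oxy}-5,5,8a-trimethyl-2-methylidenedecahydronaphthalen-1-yl]pent-2-enoic acid, via Grignard reagent 16 (not isolated), via alkenylmagnesium alkoxide 17 (not isolated), via magnesium carboxylate 18 (not isolated)
Conditions: Mg, THF, 40 °C; add to 15 + iPrMgCl (THF, −20 °C), CuI (10 mol%), 0 °C → rt; CO2 (g), −20 °C → rt; Ar purge; Ac2O, 0 °C → rt; 1 M HCl, 0 °C
Reagents that add atoms: prop-2-yn-1-ol 15, C#CCO; carbon dioxide, O=C=O; acetic anhydride, CC(=O)OC(C)=O (magnesium, [Mg], and the chloromagnesium of iPrMgCl appear only in 16–18)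
Why: Copper-catalysed anti-carbomagnesiation of the propargylic alkoxide places the alkyl group of Grignard reagent 16 on the internal alkyne carbon (C13) and magnesium on the terminal carbon (C14), held cis to the CH2O group by a five-membered chelate, so that carboxylation of 17 with retention gives the 13Z geometry, and acetylating the magnesium alkoxide of 18 before any proton source is added blocks closure to the butenolide, the mixed anhydride formed at the carboxylate being hydrolysed on work-up.

Step 10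
Reactants: 19 (2Z)-3-(acetoxymethyl)-5-[(1R,4aR,7R,8aR)-7-{[tert-butyl(dimethyl)silyl]oxy}-5,5,8a-trimethyl-2-methylidenedecahydronaphthalen-1-yl]pent-2-enoic acid
Product: 20 (2Z)-3-(acetoxymethyl)-5-[(1R,4aR,7R,8aR)-7-hydroxy-5,5,8a-trimethyl-2-methylidenedecahydronaphthalen-1-yl]pent-2-enoic acid
Conditions: HF·pyridine, pyridine, THF, 0 °C → rt
Reagents that add atoms: none
Why: Buffered HF·pyridine cleaves the secondary silyl ether by fluoride attack at silicon under conditions that should leave the allylic acetate, the carboxylic acid and the exocyclic alkene alone.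

**Compound list**

1 | (1S,5S)-(−)-verbenone [(1S,5S)-4,6,6-trimethylbicyclo[3.1.1]hept-3-en-2-one] | CC1=CC(=O)[C@H]2C[C@@H]1C2(C)C | starting material
2 | allylmagnesium bromide | C=CC[Mg]Br | starting material
3 | {[(1S,4R,5R)-4,6,6-trimethyl-4-(prop-2-en-1-yl)bicyclo[3.1.1]hept-2-en-2-yl]oxy}trimethylsilane (allyl anti to the gem-dimethyl bridge; not isolated) | C[Si](C)(C)OC1=C[C@](C)(CC=C)[C@@H]2C[C@H]1C2(C)C | intermediate
4 | (1S,4S,5S)-4,6,6-trimethyl-4-(prop-2-en-1-yl)bicyclo[3.1.1]heptan-2-one (allyl anti to the gem-dimethyl bridge) | O=C1C[C@](C)(CC=C)[C@@H]2C[C@H]1C2(C)C | intermediate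
5 | methyl bromoacetate | COC(=O)CBr | starting material
6 | lithium (1S,4R,5R)-4,6,6-trimethyl-4-(prop-2-en-1-yl)bicyclo[3.1.1]hept-2-en-2-olate (not isolated) | [Li]OC1=C[C@](C)(CC=C)[C@@H]2C[C@H]1C2(C)C | intermediate
7 | methyl 2-[(1S,3R,4R,5R)-4,6,6-trimethyl-2-oxo-4-(prop-2-en-1-yl)bicyclo[3.1.1]heptan-3-yl]acetate (ester arm cis to allyl, both anti to the gem-dimethyl bridge) | O=C1[C@H](CC(=O)OC)[C@](C)(CC=C)[C@@H]2C[C@H]1C2(C)C | intermediate
8 | 2-[4-acetoxy-5-(2-methoxy-2-oxoethyl)-6-methyl-6-(prop-2-en-1-yl)cyclohex-3-en-1-yl]propan-2-ylium (tertiary C4 cation, ring substituents configured as in 7; not isolated) | CC(=O)OC1=CC[C@H]([C+](C)C)[C@@](C)(CC=C)[C@H]1CC(=O)OC | intermediate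
9 | methyl 2-[(1R,4aR,7R,8aR)-2,7-diacetoxy-5,5,8a-trimethyl-1,4,4a,5,6,7,8,8a-octahydronaphthalen-1-yl]acetate (trans-fused; C7=C8 enol acetate; C2 acetate equatorial; C9 arm trans to the C10 methyl) | CC(=O)OC1=CC[C@@H]2C(C)(C)C[C@@H](OC(C)=O)C[C@@]2(C)[C@H]1CC(=O)OC | intermediate
10 | methyl 2-[(1S,4aR,7R,8aR)-7-hydroxy-5,5,8a-trimethyl-2-oxodecahydronaphthalen-1-yl]acetate (C9 arm equatorial, cis to the C10 methyl) | O=C1CC[C@@H]2C(C)(C)C[C@@H](O)C[C@@]2(C)[C@@H]1CC(=O)OC | intermediate
11 | methyl 2-[(1S,4aR,7R,8aR)-7-{[tert-butyl(dimethyl)silyl]oxy}-5,5,8a-trimethyl-2-oxodecahydronaphthalen-1-yl]acetate | O=C1CC[C@@H]2C(C)(C)C[C@@H](O[Si](C)(C)C(C)(C)C)C[C@@]2(C)[C@@H]1CC(=O)OC | intermediate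
12 | methyl 2-[(1R,4aR,7R,8aR)-7-{[tert-butyl(dimethyl)silyl]oxy}-5,5,8a-trimethyl-2-methylidenedecahydronaphthalen-1-yl]acetate | C=C1CC[C@@H]2C(C)(C)C[C@@H](O[Si](C)(C)C(C)(C)C)C[C@@]2(C)[C@@H]1CC(=O)OC | intermediate
13 | 2-[(1R,4aR,7R,8aR)-7-{[tert-butyl(dimethyl)silyl]oxy}-5,5,8a-trimethyl-2-methylidenedecahydronaphthalen-1-yl]ethan-1-ol | C=C1CC[C@@H]2C(C)(C)C[C@@H](O[Si](C)(C)C(C)(C)C)C[C@@]2(C)[C@@H]1CCO | intermediate
14 | (1R,4aR,7R,8aR)-1-(2-bromoethyl)-7-{[tert-butyl(dimethyl)silyl]oxy}-5,5,8a-trimethyl-2-methylidenedecahydronaphthalene | C=C1CC[C@@H]2C(C)(C)C[C@@H](O[Si](C)(C)C(C)(C)C)C[C@@]2(C)[C@@H]1CCBr | intermediate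
15 | prop-2-yn-1-ol (propargyl alcohol) | C#CCO | starting material
16 | 2-[(1R,4aR,7R,8aR)-7-{[tert-butyl(dimethyl)silyl]oxy}-5,5,8a-trimethyl-2-methylidenedecahydronaphthalen-1-yl]ethylmagnesium bromide (not isolated) | C=C1CC[C@@H]2C(C)(C)C[C@@H](O[Si](C)(C)C(C)(C)C)C[C@@]2(C)[C@@H]1CC[Mg]Br | intermediate
17 | alkenylmagnesium alkoxide BrMg–C14H=C13(CH2OMgCl)–CH2CH2–decalinyl, magnesium on C14 cis to the CH2O group, decalinyl as in 14 (not isolated) | C=C1CC[C@@H]2C(C)(C)C[C@@H](O[Si](C)(C)C(C)(C)C)C[C@@]2(C)[C@@H]1CC/C(CO[Mg]Cl)=C/[Mg]Br | intermediate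
18 | bromomagnesium (2Z)-3-{[(chloromagnesio)oxy]methyl}-5-(decalinyl as in 14)pent-2-enoate (not isolated) | C=C1CC[C@@H]2C(C)(C)C[C@@H](O[Si](C)(C)C(C)(C)C)C[C@@]2(C)[C@@H]1CC/C(CO[Mg]Cl)=C/C(=O)O[Mg]Br | intermediate
19 | (2Z)-3-(acetoxymethyl)-5-[(1R,4aR,7R,8aR)-7-{[tert-butyl(dimethyl)silyl]oxy}-5,5,8a-trimethyl-2-methylidenedecahydronaphthalen-1-yl]pent-2-enoic acid | C=C1CC[C@@H]2C(C)(C)C[C@@H](O[Si](C)(C)C(C)(C)C)C[C@@]2(C)[C@@H]1CC/C(=C/C(=O)O)COC(C)=O | intermediate
20 | (2Z)-3-(acetoxymethyl)-5-[(1R,4aR,7R,8aR)-7-hydroxy-5,5,8a-trimethyl-2-methylidenedecahydronaphthalen-1-yl]pent-2-enoic acid (labdane numbering: 2R,5R,9R,10R; C2 hydroxyl equatorial, trans to the C10 methyl) | C=C1CC[C@@H]2C(C)(C)C[C@@H](O)C[C@@]2(C)[C@@H]1CC/C(=C/C(=O)O)COC(C)=O | target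

**Totals and risks**

Total step count: 10. Longest linear sequence: 10 steps, from verbenone 1.

Steps most likely to fail:

1. Step 3 (new cascade). The C4 cation may lose a proton to an isopropenyl or isopropylidene group, be captured by acetate, or suffer a hydride shift from C5 before the weakly nucleophilic alkene closes ring A. Reversible proton loss toward C5 could also erode the ring-fusion configuration. The fallback separates the two events using known reaction types. It sets out from 7: a short, cold BF3·OEt2/Zn(OAc)2/Ac2O treatment, as practised on nopinone-type ketones, should stop at methyl 2-[2-acetoxy-5-(2-acetoxypropan-2-yl)-6-methyl-6-(prop-2-en-1-yl)cyclohex-2-en-1-yl]acetate F1. Solvolysis of this tertiary acetate in anhydrous formic acid at rt then re-ionises C4 for a cation–olefin cyclisation with formate capture, giving methyl 2-[(1R,4aR,7R,8aR)-2-acetoxy-7-(formyloxy)-5,5,8a-trimethyl-1,4,4a,5,6,7,8,8a-octahydronaphthalen-1-yl]acetate F2. NaOMe in MeOH removes the formate and the enol acetate and equilibrates C9, so the route is rejoined at 10.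

2. Step 9. Deprotonation of the alkyne C–H by the Grignard reagent, or decay of the alkylcopper intermediate, may outrun carbomagnesiation. Incomplete O-acetylation before the carboxylate is activated would close the butenolide. The fallback builds the same alkene by syn-carbocupration of an ynoate and sets out from 14. Grignard reagent 16 is transmetallated with CuBr·SMe2 (1 equiv, THF, −78 °C) and added to tert-butyl 4-[(triethylsilyl)oxy]but-2-ynoate F3 (from triethyl(prop-2-yn-1-yloxy)silane, n-BuLi and Boc2O). Protonation at −78 °C should give tert-butyl (2Z)-5-[(1R,4aR,7R,8aR)-7-{[tert-butyl(dimethyl)silyl]oxy}-5,5,8a-trimethyl-2-methylidenedecahydronaphthalen-1-yl]-3-{[(triethylsilyl)oxy]methyl}pent-2-enoate F4. Buffered HF·pyridine at 0 °C removes only the primary allylic triethylsilyl group, giving tert-butyl (2Z)-5-(decalinyl as in 14)-3-(hydroxymethyl)pent-2-enoate F5, whose bulky ester is expected to resist lactonisation. Ac2O/pyridine gives tert-butyl (2Z)-3-(acetoxymethyl)-5-(decalinyl as in 14)pent-2-enoate F6, and TMSOTf/2,6-lutidine (CH2Cl2, 0 °C, aqueous work-up) cleaves the tert-butyl ester, rejoining the route at 19.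

3. Step 1. Direct 1,2-addition of the allyl nucleophile to the carbonyl may compete with conjugate delivery at the hindered, fully substituted β-carbon. The fallback makes the 1,2-addition deliberate and sets out from 1. Compound 2 alone (THF, −78 °C) should add anti to the gem-dimethyl bridge to give (1S,2S,5S)-4,6,6-trimethyl-2-(prop-2-en-1-yl)bicyclo[3.1.1]hept-3-en-2-ol F7. An anionic oxy-Cope rearrangement (KH, 18-crown-6, THF, rt) then transfers the allyl group suprafacially to the β-carbon on the same face, and protonation of the potassium enolate rejoins the route at 4.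

Further compounds
F1 | step 3 | methyl 2-[2-acetoxy-5-(2-acetoxypropan-2-yl)-6-methyl-6-(prop-2-en-1-yl)cyclohex-2-en-1-yl]acetate (ring substituents configured as in 7) | CC(=O)OC1=CC[C@H](C(C)(C)OC(C)=O)[C@@](C)(CC=C)[C@H]1CC(=O)OC
F2 | step 3 | methyl 2-[(1R,4aR,7R,8aR)-2-acetoxy-7-(formyloxy)-5,5,8a-trimethyl-1,4,4a,5,6,7,8,8a-octahydronaphthalen-1-yl]acetate | CC(=O)OC1=CC[C@@H]2C(C)(C)C[C@@H](OC=O)C[C@@]2(C)[C@H]1CC(=O)OC
F3 | step 9 | tert-butyl 4-[(triethylsilyl)oxy]but-2-ynoate | CC[Si](CC)(CC)OCC#CC(=O)OC(C)(C)C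
F4 | step 9 | tert-butyl (2Z)-5-[(1R,4aR,7R,8aR)-7-{[tert-butyl(dimethyl)silyl]oxy}-5,5,8a-trimethyl-2-methylidenedecahydronaphthalen-1-yl]-3-{[(triethylsilyl)oxy]methyl}pent-2-enoate | C=C1CC[C@@H]2C(C)(C)C[C@@H](O[Si](C)(C)C(C)(C)C)C[C@@]2(C)[C@@H]1CC/C(=C/C(=O)OC(C)(C)C)CO[Si](CC)(CC)CC
F5 | step 9 | tert-butyl (2Z)-5-[(1R,4aR,7R,8aR)-7-{[tert-butyl(dimethyl)silyl]oxy}-5,5,8a-trimethyl-2-methylidenedecahydronaphthalen-1-yl]-3-(hydroxymethyl)pent-2-enoate | C=C1CC[C@@H]2C(C)(C)C[C@@H](O[Si](C)(C)C(C)(C)C)C[C@@]2(C)[C@@H]1CC/C(=C/C(=O)OC(C)(C)C)CO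
F6 | step 9 | tert-butyl (2Z)-3-(acetoxymethyl)-5-[(1R,4aR,7R,8aR)-7-{[tert-butyl(dimethyl)silyl]oxy}-5,5,8a-trimethyl-2-methylidenedecahydronaphthalen-1-yl]pent-2-enoate | C=C1CC[C@@H]2C(C)(C)C[C@@H](O[Si](C)(C)C(C)(C)C)C[C@@]2(C)[C@@H]1CC/C(=C/C(=O)OC(C)(C)C)COC(C)=O
F7 | step 1 | (1S,2S,5S)-4,6,6-trimethyl-2-(prop-2-en-1-yl)bicyclo[3.1.1]hept-3-en-2-ol (allyl anti to the gem-dimethyl bridge) | CC1=C[C@@](O)(CC=C)[C@H]2C[C@@H]1C2(C)C
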